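**Plan**
Retrosynthetic cuts (labdane numbering): C9–C11 (side chain), then C3–C4 (ring A), then C4–C5 and C1–C10 together. The C6 acetate, C7 hydroxyl and C8=C9 alkene are traced back to a C9 ketone and a C6 ketal.
Enabling feature: in ring B, C9 lies between the methyl-bearing C8 and C10 and faces the oxygenated C6 across the ring. This is the pattern of the mirror-symmetric 2,6-dimethyl-1,4-benzoquinone 4-monoketal (C9 = carbonyl, C6 = ketal, C5 and C7 = the two β-carbons).
Forward order: ring B from the phenol; C4 and the C1–C3 unit are attached in step 2; ring A closes by radical C3–C4 bond formation; the side chain is joined at C9; the alkene is moved to C8=C9; C7 and C6 are oxygenated last.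
Stereochemistry: C5 from a chiral copper catalyst; C10 by alkylation anti to the C5 substituent; C7 by α-face enolate hydroxylation and C6 by α-face hydride delivery (both steered by the axial C10 and C4 methyls); 13Z from trans-hydroalumination/iodination and a stereoretentive coupling.

Key step: step 2

Assumption: the antipode of the ferrocenyl diphosphine that gives the (5S) adduct is chosen after testing both, and the C2 centre (compounds 7–9) and the C9 centre (compounds 21, 22) are carried as epimer mixtures because both are destroyed later.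

**Route**

Step 1
Reactants: 1 4-methoxy-2,6-dimethylphenol
Product: 2 4,4-dimethoxy-2,6-dimethylcyclohexa-2,5-dien-1-one
Conditions: PhI(OAc)2, MeOH, 0 °C
Reagents that add atoms: methanol, CO
Why: Hypervalent-iodine oxidative dearomatisation of a para-alkoxyphenol should capture the phenoxenium ion at the methoxy-bearing carbon with methanol and give the mirror-symmetric quinone monoketal, no stereocentre being formed.

Step 2
Reactants: 2 4,4-dimethoxy-2,6-dimethylcyclohexa-2,5-dien-1-one; 3 isopropenylmagnesium bromide; 4 methyl 2-(bromomethyl)prop-2-enoate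
Product: 6 methyl 2-{[(1S,6S)-5,5-dimethoxy-1,3-dimethyl-2-oxo-6-(prop-1-en-2-yl)cyclohex-3-en-1-yl]methyl}prop-2-enoate, via magnesium enolate 5 (not isolated)
Conditions: CuBr·SMe2 (5 mol %), 1-[2-(diphenylphosphino)ferrocenyl]ethyldicyclohexylphosphine (Josiphos, 6 mol %, enantiomer giving the S enolate), t-BuOMe/CH2Cl2, −78 °C, slow addition of 3; then 4, DMPU, −78 → 0 °C
Reagents that add atoms: none
Why: Proposed new method: a chiral copper–diphosphine complex takes the alkenyl group from the Grignard reagent, binds one enone arm of the C2v-symmetric dienone and forms C4–C5 by 1,4-addition, leaving magnesium enolate 5, which is C-alkylated by the allylic bromide (SN2 or SN2′, both giving the same C1–C10 bond). The closest known reaction type is the copper-catalysed enantioselective conjugate addition of Grignard or dialkylzinc reagents to cyclohexenones and 4,4-disubstituted cyclohexa-2,5-dienones with electrophilic trapping of the enolate; the untested element is alkenyl transfer to a dienone that carries α-methyl groups. No ring is closed in this step. C5 is set by the catalyst, which must tell apart the two enantiotopic faces of each β-carbon of 2, and C10 is set by the substrate, the electrophile entering the enolate face anti to the neighbouring isopropenyl group. The step needs 1,4- over 1,2-selectivity, which the two α-methyl groups flanking the carbonyl and the soft copper nucleophile should secure, and single addition, which is secured because the second enone arm is part of the cross-conjugated enolate until the alkylation. Over-alkylation cannot occur because C10 becomes quaternary.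

Step 3
Reactants: 6 methyl 2-{[(1S,6S)-5,5-dimethoxy-1,3-dimethyl-2-oxo-6-(prop-1-en-2-yl)cyclohex-3-en-1-yl]methyl}prop-2-enoate
Product: 7 methyl (4aS,8aS)-5,5-dimethoxy-4,4,7,8a-tetramethyl-8-oxo-1,2,3,4,4a,5,8,8a-octahydronaphthalene-2-carboxylate (C2 epimers)
Conditions: Fe(acac)3 (30 mol %), PhSiH3, EtOH, 60 °C
Reagents that add atoms: none
Why: Metal-hydride hydrogen-atom transfer (Mukaiyama type) to the electron-rich isopropenyl group should give the tertiary C4 radical, which adds 6-endo to the CH2 terminus of the 2-substituted acrylate (Giese addition; 5-exo would be contra-polar and give a primary radical), the ring fusion being fixed as trans by C5 and C10 and the new C2 centre being of no consequence.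

Step 4
Reactants: 7 methyl (4aS,8aS)-5,5-dimethoxy-4,4,7,8a-tetramethyl-8-oxo-1,2,3,4,4a,5,8,8a-octahydronaphthalene-2-carboxylate
Product: 8 (4aS,8aS)-5,5-dimethoxy-4,4,7,8a-tetramethyl-8-oxo-1,2,3,4,4a,5,8,8a-octahydronaphthalene-2-carboxylic acid (C2 epimers)
Conditions: LiOH, THF/MeOH/H2O, rt; then 1 M HCl to pH 5, 0 °C
Reagents that add atoms: lithium hydroxide, [Li+].[OH-]
Why: Saponification of an unhindered secondary methyl ester should leave the base-stable ketal and the non-enolisable enone untouched, and the acidification is held at pH 5 so that the ketal survives.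

Step 5
Reactants: 8 (4aS,8aS)-5,5-dimethoxy-4,4,7,8a-tetramethyl-8-oxo-1,2,3,4,4a,5,8,8a-octahydronaphthalene-2-carboxylic acid
Product: 10 (4aS,8aS)-4,4-dimethoxy-2,5,5,8a-tetramethyl-4a,5,6,7,8,8a-hexahydronaphthalen-1(4H)-one, via thiohydroxamate ester 9 (not isolated)
Conditions: N-hydroxypyridine-2-thione, DCC, DMAP (cat.), CH2Cl2, 0 °C → rt, dark; then t-BuSH, visible light, THF, rt
Reagents that add atoms: none
Why: Barton reductive decarboxylation should fragment the thiohydroxamate ester to the secondary C2 radical, which takes hydrogen from the thiol in a chain process and so removes the carboxyl group and the C2 stereocentre under neutral conditions.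

Step 6
Reactants: 11 but-2-yn-1-ol
Product: 13 (2Z)-3-iodobut-2-en-1-ol, via cyclic alkenylalanate 12 (not isolated)
Conditions: NaAlH2(OCH2CH2OMe)2 (Red-Al), THF, 0 °C → rt; then I2, THF, −78 → 0 °C
Reagents that add atoms: iodine, II
Why: trans-Hydroalumination of the propargylic alcohol through the cyclic alkoxyalanate places aluminium on C3 cis to the CH2O group, and iodinolysis with retention should give the (Z)-iodoalkene that later fixes the C13=C14 geometry.

Step 7
Reactants: 13 (2Z)-3-iodobut-2-en-1-ol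
Product: 14 tert-butyl{[(2Z)-3-iodobut-2-en-1-yl]oxy}diphenylsilane
Conditions: TBDPSCl, imidazole, CH2Cl2, 0 °C → rt
Reagents that add atoms: tert-butyl(chloro)diphenylsilane, CC(C)(C)[Si](Cl)(c1ccccc1)c1ccccc1
Why: Routine silylation of a primary allylic alcohol installs a group chosen to survive t-BuLi, dilute aqueous acid, SmI2 and hydride later in the route.

Step 8
Reactants: 14 tert-butyl{[(2Z)-3-iodobut-2-en-1-yl]oxy}diphenylsilane
Product: 15 tert-butyl{[(2Z)-3-methylpenta-2,4-dien-1-yl]oxy}diphenylsilane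
Conditions: tributyl(vinyl)stannane, Pd(PPh3)4 (5 mol %), CuI (10 mol %), DMF, 40 °C
Reagents that add atoms: tributyl(vinyl)stannane, C=C[Sn](CCCC)(CCCC)CCCC
Why: Stille coupling of an alkenyl iodide with a vinylstannane proceeds with retention of alkene geometry, so the new C12 carbon should end cis to C15.

Step 9
Reactants: 15 tert-butyl{[(2Z)-3-methylpenta-2,4-dien-1-yl]oxy}diphenylsilane
Product: 17 (3Z)-5-[(tert-butyldiphenylsilyl)oxy]-3-methylpent-3-en-1-ol, via alkylborane 16 (not isolated)
Conditions: 9-BBN, THF, 0 °C → rt; then NaOH, H2O2, 0 °C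
Reagents that add atoms: hydrogen peroxide, OO
Why: Hydroboration–oxidation with the bulky 9-BBN should engage only the monosubstituted alkene of the diene and place boron on its terminal carbon, leaving the trisubstituted (Z)-alkene intact.

Step 10
Reactants: 17 (3Z)-5-[(tert-butyldiphenylsilyl)oxy]-3-methylpent-3-en-1-ol
Product: 18 tert-butyl{[(2Z)-5-iodo-3-methylpent-2-en-1-yl]oxy}diphenylsilane
Conditions: I2, PPh3, imidazole, CH2Cl2, 0 °C
Reagents that add atoms: iodine, II
Why: Appel-type iodination (SN2 displacement of the alkoxyphosphonium ion) converts the primary alcohol into the iodide without touching the silyl ether or the alkene.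

Step 11
Reactants: 18 tert-butyl{[(2Z)-5-iodo-3-methylpent-2-en-1-yl]oxy}diphenylsilane; 10 (4aS,8aS)-4,4-dimethoxy-2,5,5,8a-tetramethyl-4a,5,6,7,8,8a-hexahydronaphthalen-1(4H)-one
Product: 22 (13Z)-15-[(tert-butyldiphenylsilyl)oxy]-9-hydroxylabda-7,13-dien-6-one (C9 epimers), via alkyllithium 19 (not isolated), via alkylcerium dichloride 20 (not isolated), via ketal carbinol 21 (not isolated)
Conditions: 18, t-BuLi (2.1 equiv), Et2O/pentane, −78 °C; CeCl3, THF, −78 °C; then 10, −78 → −20 °C; then 1 M HCl, THF, 0 °C → rt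
Reagents that add atoms: water, O
Why: Lithium–iodine exchange and transmetalation give an oxophilic, weakly basic organocerium reagent that should add 1,2 to the hindered, non-enolisable C9 ketone, after which the now simple allylic dimethyl ketal is hydrolysed in the acidic work-up to the γ-hydroxy enone.

Step 12
Reactants: 22 (13Z)-15-[(tert-butyldiphenylsilyl)oxy]-9-hydroxylabda-7,13-dien-6-one
Product: 23 (13Z)-15-[(tert-butyldiphenylsilyl)oxy]labda-8,13-dien-6-one
Conditions: SmI2 (3 equiv), THF/MeOH, −78 °C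
Reagents that add atoms: none
Why: SmI2 reduction of a γ-oxygenated enone (vinylogous α-deoxygenation) should place carbanion character on C8, expel the C9 oxygen to form the C8=C9 alkene, and give the deconjugated ketone by kinetic protonation of the dienolate at C7.

Step 13
Reactants: 23 (13Z)-15-[(tert-butyldiphenylsilyl)oxy]labda-8,13-dien-6-one
Product: 25 (13Z)-15-[(tert-butyldiphenylsilyl)oxy]-7α-hydroxylabda-8,13-dien-6-one, via potassium dienolate 24 (not isolated)
Conditions: KN(SiMe3)2, THF, −78 °C; then 3-phenyl-2-(phenylsulfonyl)oxaziridine, −78 °C; AcOH quench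
Reagents that add atoms: 3-phenyl-2-(phenylsulfonyl)oxaziridine, O=S(=O)(c1ccccc1)N1OC1c1ccccc1
Why: Enolate hydroxylation with an N-sulfonyloxaziridine should follow deprotonation at the doubly activated C7 and occur at the α-carbon of the dienolate on the axial α-face, opposite the angular C10 methyl, which sets C7 as 7α-OH (7S).

Step 14
Reactants: 25 (13Z)-15-[(tert-butyldiphenylsilyl)oxy]-7α-hydroxylabda-8,13-dien-6-one
Product: 26 (13Z)-15-[(tert-butyldiphenylsilyl)oxy]labda-8,13-diene-6β,7α-diol
Conditions: NaBH4, MeOH/THF, −20 → 0 °C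
Reagents that add atoms: none
Why: Hydride reduction under steric approach control should deliver hydride to the α-face of the C6 ketone, because the β-face is shielded by the syn-axial C10 and C4 methyl groups, and so give the axial 6β-alcohol (6S) trans to the 7α-hydroxyl.

Step 15
Reactants: 26 (13Z)-15-[(tert-butyldiphenylsilyl)oxy]labda-8,13-diene-6β,7α-diol
Product: 27 (13Z)-15-[(tert-butyldiphenylsilyl)oxy]-7α-[(triethylsilyl)oxy]labda-8,13-dien-6β-ol
Conditions: TESCl (1.1 equiv), imidazole, CH2Cl2, −20 → 0 °C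
Reagents that add atoms: chlorotriethylsilane, CC[Si](Cl)(CC)CC
Why: Selective silylation should occur at the accessible allylic 7α-hydroxyl, since the 6β-hydroxyl is 1,3-diaxial to two methyl groups and far slower to react.

Step 16
Reactants: 27 (13Z)-15-[(tert-butyldiphenylsilyl)oxy]-7α-[(triethylsilyl)oxy]labda-8,13-dien-6β-ol
Product: 28 (13Z)-15-[(tert-butyldiphenylsilyl)oxy]-7α-[(triethylsilyl)oxy]labda-8,13-dien-6β-yl acetate
Conditions: Ac2O, DMAP, pyridine, 50 °C
Reagents that add atoms: acetic anhydride, CC(=O)OC(C)=O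
Why: DMAP-catalysed acylation through the N-acetylpyridinium ion at raised temperature should acetylate the remaining hindered axial hydroxyl, and the trans-diaxial O6/O7 arrangement rules out silyl or acyl migration.

Step 17
Reactants: 28 (13Z)-15-[(tert-butyldiphenylsilyl)oxy]-7α-[(triethylsilyl)oxy]labda-8,13-dien-6β-yl acetate
Product: 29 (13Z)-6β-acetoxylabda-8,13-diene-7α,15-diol (CNP0183298.2)
Conditions: Bu4NF, AcOH (1:1), THF, 0 °C → rt
Reagents that add atoms: none
Why: Fluoride-mediated cleavage of both silyl ethers in an acetic-acid-buffered medium should free the C7 and C15 hydroxyls while the hindered C6 acetate stays in place.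

**Compound list**
1 | 4-methoxy-2,6-dimethylphenol | COc1cc(C)c(O)c(C)c1 | starting material
2 | 4,4-dimethoxy-2,6-dimethylcyclohexa-2,5-dien-1-one | COC1(OC)C=C(C)C(=O)C(C)=C1 | intermediate
3 | isopropenylmagnesium bromide, CH2=C(CH3)MgBr (THF solution) | C=C(C)[Mg]Br | starting material
4 | methyl 2-(bromomethyl)prop-2-enoate | C=C(CBr)C(=O)OC | starting material
5 | bromomagnesium (3S)-4,4-dimethoxy-2,6-dimethyl-3-(prop-1-en-2-yl)cyclohexa-1,5-dien-1-olate | COC1(OC)C=C(C)C(O[Mg]Br)=C(C)[C@@H]1C(C)=C | intermediate (not isolated)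
6 | methyl 2-{[(1S,6S)-5,5-dimethoxy-1,3-dimethyl-2-oxo-6-(prop-1-en-2-yl)cyclohex-3-en-1-yl]methyl}prop-2-enoate (labdane C5 S, C10 S; isopropenyl trans to the acrylate arm) | COC1(OC)C=C(C)C(=O)[C@@](C)(CC(=C)C(=O)OC)[C@@H]1C(C)=C | intermediate
7 | methyl (4aS,8aS)-5,5-dimethoxy-4,4,7,8a-tetramethyl-8-oxo-1,2,3,4,4a,5,8,8a-octahydronaphthalene-2-carboxylate, trans-fused, C2 epimers | COC1(OC)C=C(C)C(=O)[C@@]2(C)CC(C(=O)OC)CC(C)(C)[C@H]12 | intermediate
8 | (4aS,8aS)-5,5-dimethoxy-4,4,7,8a-tetramethyl-8-oxo-1,2,3,4,4a,5,8,8a-octahydronaphthalene-2-carboxylic acid, C2 epimers | COC1(OC)C=C(C)C(=O)[C@@]2(C)CC(C(=O)O)CC(C)(C)[C@H]12 | intermediate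
9 | 2-thioxopyridin-1(2H)-yl ester of acid 8 (thiohydroxamate ester) | COC1(OC)C=C(C)C(=O)[C@@]2(C)CC(C(=O)ON3C=CC=CC3=S)CC(C)(C)[C@H]12 | intermediate (not isolated)
10 | (4aS,8aS)-4,4-dimethoxy-2,5,5,8a-tetramethyl-4a,5,6,7,8,8a-hexahydronaphthalen-1(4H)-one (labdane C9 ketone, C7=C8, C6 dimethyl ketal) | COC1(OC)C=C(C)C(=O)[C@@]2(C)CCCC(C)(C)[C@H]12 | intermediate
11 | but-2-yn-1-ol | CC#CCO | starting material
12 | sodium 2,2-bis(2-methoxyethoxy)-3-methyl-2,5-dihydro-1,2-oxaluminol-2-uide (cyclic alkenylalanate) | CC1=CCO[Al-]1(OCCOC)OCCOC.[Na+] | intermediate (not isolated)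
13 | (2Z)-3-iodobut-2-en-1-ol | C/C(I)=C/CO | intermediate
14 | tert-butyl{[(2Z)-3-iodobut-2-en-1-yl]oxy}diphenylsilane | C/C(I)=C/CO[Si](c1ccccc1)(c1ccccc1)C(C)(C)C | intermediate
15 | tert-butyl{[(2Z)-3-methylpenta-2,4-dien-1-yl]oxy}diphenylsilane | C=C/C(C)=C\CO[Si](c1ccccc1)(c1ccccc1)C(C)(C)C | intermediate
16 | 9-{(3Z)-5-[(tert-butyldiphenylsilyl)oxy]-3-methylpent-3-en-1-yl}-9-borabicyclo[3.3.1]nonane | B1(CC/C(C)=C\CO[Si](c2ccccc2)(c2ccccc2)C(C)(C)C)C2CCCC1CCC2 | intermediate (not isolated)
17 | (3Z)-5-[(tert-butyldiphenylsilyl)oxy]-3-methylpent-3-en-1-ol | OCC/C(C)=C\CO[Si](c1ccccc1)(c1ccccc1)C(C)(C)C | intermediate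
18 | tert-butyl{[(2Z)-5-iodo-3-methylpent-2-en-1-yl]oxy}diphenylsilane | ICC/C(C)=C\CO[Si](c1ccccc1)(c1ccccc1)C(C)(C)C | intermediate
19 | {(3Z)-5-[(tert-butyldiphenylsilyl)oxy]-3-methylpent-3-en-1-yl}lithium | [Li]CC/C(C)=C\CO[Si](c1ccccc1)(c1ccccc1)C(C)(C)C | intermediate (not isolated)
20 | {(3Z)-5-[(tert-butyldiphenylsilyl)oxy]-3-methylpent-3-en-1-yl}cerium dichloride | Cl[Ce](Cl)CC/C(C)=C\CO[Si](c1ccccc1)(c1ccccc1)C(C)(C)C | intermediate (not isolated)
21 | (13Z)-15-[(tert-butyldiphenylsilyl)oxy]-6,6-dimethoxylabda-7,13-dien-9-ol (C9 epimers; 5α-H, 10β-CH3) | COC1(OC)C=C(C)C(O)(CC/C(C)=C\CO[Si](c3ccccc3)(c3ccccc3)C(C)(C)C)[C@@]2(C)CCCC(C)(C)[C@H]12 | intermediate (not isolated)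
22 | (13Z)-15-[(tert-butyldiphenylsilyl)oxy]-9-hydroxylabda-7,13-dien-6-one (C9 epimers; 5S,10S) | O=C1C=C(C)C(O)(CC/C(C)=C\CO[Si](c3ccccc3)(c3ccccc3)C(C)(C)C)[C@@]2(C)CCCC(C)(C)[C@H]12 | intermediate
23 | (13Z)-15-[(tert-butyldiphenylsilyl)oxy]labda-8,13-dien-6-one (5S,10S) | O=C1CC(C)=C(CC/C(C)=C\CO[Si](c3ccccc3)(c3ccccc3)C(C)(C)C)[C@@]2(C)CCCC(C)(C)[C@H]12 | intermediate
24 | potassium 6,8-dienolate of ketone 23 (O–K on C6, C6=C7, C8=C9) | [K]OC1=CC(C)=C(CC/C(C)=C\CO[Si](c3ccccc3)(c3ccccc3)C(C)(C)C)[C@@]2(C)CCCC(C)(C)[C@H]12 | intermediate (not isolated)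
25 | (13Z)-15-[(tert-butyldiphenylsilyl)oxy]-7α-hydroxylabda-8,13-dien-6-one (5S,7S,10S) | O=C1[C@@H](O)C(C)=C(CC/C(C)=C\CO[Si](c3ccccc3)(c3ccccc3)C(C)(C)C)[C@@]2(C)CCCC(C)(C)[C@H]12 | intermediate
26 | (13Z)-15-[(tert-butyldiphenylsilyl)oxy]labda-8,13-diene-6β,7α-diol (5S,6S,7S,10S) | O[C@@H]1[C@@H](O)C(C)=C(CC/C(C)=C\CO[Si](c3ccccc3)(c3ccccc3)C(C)(C)C)[C@@]2(C)CCCC(C)(C)[C@H]12 | intermediate
27 | (13Z)-15-[(tert-butyldiphenylsilyl)oxy]-7α-[(triethylsilyl)oxy]labda-8,13-dien-6β-ol | O[C@@H]1[C@@H](O[Si](CC)(CC)CC)C(C)=C(CC/C(C)=C\CO[Si](c3ccccc3)(c3ccccc3)C(C)(C)C)[C@@]2(C)CCCC(C)(C)[C@H]12 | intermediate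
28 | (13Z)-15-[(tert-butyldiphenylsilyl)oxy]-7α-[(triethylsilyl)oxy]labda-8,13-dien-6β-yl acetate | CC(=O)O[C@@H]1[C@@H](O[Si](CC)(CC)CC)C(C)=C(CC/C(C)=C\CO[Si](c3ccccc3)(c3ccccc3)C(C)(C)C)[C@@]2(C)CCCC(C)(C)[C@H]12 | intermediate
29 | (13Z)-6β-acetoxylabda-8,13-diene-7α,15-diol = (1S,2S,4aS,8aS)-2-hydroxy-4-[(3Z)-5-hydroxy-3-methylpent-3-en-1-yl]-3,4a,8,8-tetramethyl-1,2,4a,5,6,7,8,8a-octahydronaphthalen-1-yl acetate | CC(=O)O[C@@H]1[C@@H](O)C(C)=C(CC/C(C)=C\CO)[C@@]2(C)CCCC(C)(C)[C@H]12 | target

**Step count and risks**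
Total: 17 steps. Longest linear sequence: 12 steps (steps 1–5 and 11–17 from phenol 1; the side-chain branch, steps 6–10 and 11–17, is equally long).

Step 2 (labelled step). What may go wrong: weak discrimination between the two enantiotopic faces of each enone arm, slow alkenyl transfer from copper to the α-methylated β-carbon with 1,2-addition taking over, or incomplete C-alkylation of the magnesium enolate. Fallback with known chemistry, forming the same two bonds in two flasks: starting from dienone 2, a rhodium-catalysed asymmetric 1,4-addition of potassium isopropenyltrifluoroborate ([Rh(cod)2]BF4, BINAP, Et3N, toluene/H2O; Hayashi–Miyaura type, a reaction class already used for alkenyl transfer to quinone monoketals) should give (5R)-4,4-dimethoxy-2,6-dimethyl-5-(prop-1-en-2-yl)cyclohex-2-en-1-one F1 as a mixture at the methyl-bearing α-carbon. That carbon is the only enolisable position, so deprotonation with KN(SiMe3)2 in THF at −78 °C and alkylation with bromide 4 anti to the isopropenyl group should return to compound 6.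

Step 12. What may go wrong: protonation of the reduced enone before the C9 oxygen leaves, so that conjugate reduction with retention of the hydroxyl competes, or drift of the new alkene into conjugation with the C6 ketone. Fallback that forms the C9–C11 bond by cross-coupling instead of addition/deoxygenation: starting from enone ketal 10, conjugate reduction with LiBH(s-Bu)3 in THF at −78 °C and trapping of the enolate with PhNTf2 should give (4aS,8aS)-4,4-dimethoxy-2,5,5,8a-tetramethyl-3,4,4a,5,6,7,8,8a-octahydronaphthalen-1-yl trifluoromethanesulfonate F2. Alkyllithium 19 (from iodide 18) is converted with ZnCl2 into {(3Z)-5-[(tert-butyldiphenylsilyl)oxy]-3-methylpent-3-en-1-yl}zinc chloride F3, and Negishi coupling of F2 with F3 (Pd(PPh3)4, THF/NMP, 50 °C) should give (13Z)-15-[(tert-butyldiphenylsilyl)oxy]-6,6-dimethoxylabda-8,13-diene F4. Mild hydrolysis of the ketal (pyridinium p-toluenesulfonate, acetone/H2O, rt) then comes back to the route at compound 23, bypassing steps 11 and 12.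

Step 16. What may go wrong: incomplete acylation of the congested axial C6 hydroxyl beside the bulky triethylsilyl ether, or loss of that silyl group under the forcing conditions. Fallback that moves the selectivity from the acylation to the deacylation: starting from diol 26, desilylation (Bu4NF, THF) should give (13Z)-labda-8,13-diene-6β,7α,15-triol F5. Exhaustive acetylation (excess Ac2O, DMAP, Et3N, 60 °C), now beside a small acetate instead of a silyl ether, should give (13Z)-labda-8,13-diene-6β,7α,15-triyl triacetate F6. Controlled methanolysis (K2CO3, MeOH, 0 °C) should then remove the exposed primary C15 and allylic C7 acetates faster than the shielded 6β-acetate and arrive at target 29, replacing steps 15–17.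

**Further compounds**
F1 | step 2 | (5R)-4,4-dimethoxy-2,6-dimethyl-5-(prop-1-en-2-yl)cyclohex-2-en-1-one (C6 epimers) | COC1(OC)C=C(C)C(=O)C(C)[C@@H]1C(C)=C
F2 | step 12 | (4aS,8aS)-4,4-dimethoxy-2,5,5,8a-tetramethyl-3,4,4a,5,6,7,8,8a-octahydronaphthalen-1-yl trifluoromethanesulfonate | COC1(OC)CC(C)=C(OS(=O)(=O)C(F)(F)F)[C@@]2(C)CCCC(C)(C)[C@H]12
F3 | step 12 | {(3Z)-5-[(tert-butyldiphenylsilyl)oxy]-3-methylpent-3-en-1-yl}zinc chloride | Cl[Zn]CC/C(C)=C\CO[Si](c1ccccc1)(c1ccccc1)C(C)(C)C
F4 | step 12 | (13Z)-15-[(tert-butyldiphenylsilyl)oxy]-6,6-dimethoxylabda-8,13-diene | COC1(OC)CC(C)=C(CC/C(C)=C\CO[Si](c3ccccc3)(c3ccccc3)C(C)(C)C)[C@@]2(C)CCCC(C)(C)[C@H]12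
F5 | step 16 | (13Z)-labda-8,13-diene-6β,7α,15-triol | O[C@@H]1[C@@H](O)C(C)=C(CC/C(C)=C\CO)[C@@]2(C)CCCC(C)(C)[C@H]12
F6 | step 16 | (13Z)-labda-8,13-diene-6β,7α,15-triyl triacetate | CC(=O)O[C@@H]1[C@@H](OC(C)=O)C(C)=C(CC/C(C)=C\COC(C)=O)[C@@]2(C)CCCC(C)(C)[C@H]12
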